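**Straight trap.** Beware a nearly straight curve: on the oak run it can hide a slow loss of target.

| flask | starting material | free catalyst | remark | time |
|---|---|---|---|---|
| oak | 0.60 M | 1.6 mM | run made earlier |  |
| green | 0.60 M | 2.4 mM |  | 1.0 h |
| blue | 1.2 M | 2.4 mM |  | 1.0 h |
| amber | 2.5 M | 2.4 mM |  | 1.0 h |

oak run (percent of the starting material charged)

| time / min | target / % |
|---|---|
| 1.50 | 4.2 |
| 3.00 | 8.1 |
| 6.00 | 15.3 |
| 12.0 | 32.1 |
| 20.0 | 51.3 |

(readings scatter by 0.5 percentage points)

- "hardly changes" means that all values lie within two and a half points (for a concentration: within two and a half percent of the largest)
- no earlier run changes the charge of free catalyst; that part of a forecast is a guess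

- amount of target at the end, in percent of the starting material charged for green, blue, amber, in this order
- how the row runs (rises all the way / rises, then falls / hardly changes / falls, then rises / falls all the way)

**Main step.** First take target as made at a steady rate, zero order in starting material. The last oak reading averages 0.0256 min⁻¹ of the charge, while the reading at 3.00 min averages 0.0270 min⁻¹, so the late average is lower.

**Slow loss.** Now add a first-order loss of target. Target in the oak flask has stood, on average, for half the elapsed time, so the two averages give a loss constant of 0.00588 min⁻¹. With a scatter of 0.5 percentage points on a reading of 8.1%, treat this value as rough.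

**Second round.** Put that loss back into the last oak reading. The making rate per catalyst then reads 10.2 min⁻¹.

**The rest.** Assume the rate follows c(free catalyst), which is a guess. Dividing c(starting material) by this rate gives an emptying time of 24.5 min for green and 48.9 min for blue, and both are shorter than the run. Amber needs 102 min, longer than the run, so it makes 58.9% of its charge.

**Mean age.** A flask that empties at a given time ends with target that has stood for the run time minus half the emptying time. An unemptied flask has stood for half the run time. Call this the mean age: green 47.8 min, blue 35.5 min, amber 30.0 min. Decay at the loss constant over the mean age gives my row: 75.5%, 81.2%, 49.4%. Green's target is older than blue's. My row rises, then falls.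

**The forecast.** The forecast says 100%, 98%, 56%, a row that falls all the way, on the ground that “the reaction is close to zero order in starting material”. It stands above my row at each point.

**The flask.** The row is 83.3%, 87.3%, 52.6%: it rises, then falls.

    target ⇌ isomer of the product (K = 1.50, k = 0.00410 min⁻¹)
    catalyst intermediate ⇌ free catalyst + target (K = 0.470 M, k = 10.4 min⁻¹)
    free catalyst ⇌ dormant form (K = 0.450, k = 0.0237 min⁻¹)
    starting material + free catalyst → catalyst intermediate (k = 1190 L mol⁻¹ min⁻¹)

**Green's loss.** In green, target has a forward half-life of 2.8 h towards the isomer of the product, longer than its mean age of 47.8 min, and at 1.00 h the isomer of the product stands at 16.5%, or 0.00346 min⁻¹ of the charge per minute of mean age. Multiplied by blue's mean age of 35.5 min, that gives 12.3%, and at 1.00 h blue holds 12.6% of the isomer of the product.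

(Readings and results are simulated from invented constants; noise was put on by code.)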